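**Plan** (rings lettered A–E from the 2,4,6-trihydroxyphenyl end)
- Enabling feature: ring A is a benzene-1,3,5-triol whose C2, the carbon between the C1 and C3 hydroxyls, carries the ether oxygen to ring B. Its six carbons map onto a hexanoate with oxygen on C1, C3 and C5 and the aryloxy group on C6, so the ring can be closed by a carbon Claisen condensation of C6 onto the ester carbon C1.
- Cuts, in order: the ten O–CH3 bonds; the ring A C–C bond between the aryloxy-bearing carbon and its neighbouring C–OH carbon; the chain C4–C5 bond (vinylogous Claisen on a Weinreb amide); the ring C–O–ring D ether; the O–CH2 bond on ring B; the B–O–C and D–O–E ethers.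
- Forward: rings B, C, D and E are bought as arenes and joined by three copper-mediated C–O couplings (D–E, B–C, then BC + DE). The chain is grown on the ring B oxygen, and ring A is the only ring made, last.
- Strengthening: the C3 carbonyl of the triketide is carried as its methyl enol ether. The free 3,5-diketo ester would rest as a polyanion with a deactivated ester or lactonise irreversibly to a 4-hydroxy-2-pyrone; the enol ether keeps the ester electrophilic and makes O-acylation reversible.
- Stereochemistry: the target has no stereocentre and no hindered axis, so nothing has to be set. The E enol ether of the Claisen precursor comes from the commercial crotonate 13.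

Key step: step 8

Assumption: the target is achiral (no stereocentre, freely rotating diaryl ethers), so "single enantiomer" is read as the one compound drawn. Compounds 1, 2, 4, 8 and 13 are taken as catalogue chemicals.

Abbreviation: ArO– = 4-[2-[3,5-dimethoxy-4-(3,4,5-trimethoxyphenoxy)phenoxy]-3,5-dimethoxyphenoxy]-3,5-dimethoxyphenoxy, i.e. rings B–E with nine methyl ethers, bound through the ring B oxygen para to the B–C ether.

**Route**

Step 1
Reactants: 1 4-bromo-2,6-dimethoxyphenol; 2 (3,4,5-trimethoxyphenyl)boronic acid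
Product: 3 5-(4-bromo-2,6-dimethoxyphenoxy)-1,2,3-trimethoxybenzene
Conditions: Cu(OAc)2 (1 equiv, held as Cu(II) by air), pyridine, 4 Å MS, CH2Cl2, dry air, rt
Reagents that add atoms: none
Why: Chan–Lam oxidative O-arylation runs at room temperature, accepts doubly ortho-substituted phenols and leaves the aryl bromide untouched, which is why ring E is brought in as the boronic acid and not as a halide.

Step 2
Reactants: 1 4-bromo-2,6-dimethoxyphenol; 4 2-bromo-4,6-dimethoxybenzaldehyde
Product: 5 2-(4-bromo-2,6-dimethoxyphenoxy)-4,6-dimethoxybenzaldehyde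
Conditions: CuI (10 mol%), picolinic acid (20 mol%), K3PO4, DMSO, 80 °C, Ar; 4 in slight excess
Reagents that add atoms: none
Why: Ullmann diaryl ether synthesis in which the bromide of 4 is activated by its ortho-formyl group, while the bromide of 1 sits para to a phenoxide and that of 5 on an unactivated electron-rich ring, so the coupling should stop after one C–O bond.

Step 3
Reactants: 5 2-(4-bromo-2,6-dimethoxyphenoxy)-4,6-dimethoxybenzaldehyde
Product: 7 2-(4-hydroxy-2,6-dimethoxyphenoxy)-4,6-dimethoxybenzaldehyde, via pinacol boronate 6 (not isolated)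
Conditions: B2pin2, PdCl2(dppf) (3 mol%), KOAc, dioxane, 90 °C; filter; then Me3NO, THF, 50 °C; aq. NH4Cl
Reagents that add atoms: trimethylamine N-oxide, C[N+](C)(C)[O-] (the phenol oxygen); bis(pinacolato)diboron, CC1(C)OB(OC1(C)C)B1OC(C)(C)C(C)(C)O1 (the boryl group of 6 only)
Why: Miyaura borylation of the aryl bromide followed by amine N-oxide oxidation of the C–B bond turns Br into OH without hydroxide or peroxide, so the aldehyde and the aryloxy group ortho to it are not attacked.

Step 4
Reactants: 7 2-(4-hydroxy-2,6-dimethoxyphenoxy)-4,6-dimethoxybenzaldehyde; 8 2-chloro-N-methoxy-N-methylacetamide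
Product: 9 2-[4-(2-formyl-3,5-dimethoxyphenoxy)-3,5-dimethoxyphenoxy]-N-methoxy-N-methylacetamide
Conditions: K2CO3, NaI (10 mol%), DMF, 60 °C
Reagents that add atoms: none
Why: Williamson ether synthesis of the unhindered phenol with an α-chloro amide (iodide-assisted) puts C5 and C6 of the future ring A chain on the ring B oxygen as a Weinreb amide that tolerates the next two steps.

Step 5
Reactants: 9 2-[4-(2-formyl-3,5-dimethoxyphenoxy)-3,5-dimethoxyphenoxy]-N-methoxy-N-methylacetamide
Product: 11 2-[4-(2-hydroxy-3,5-dimethoxyphenoxy)-3,5-dimethoxyphenoxy]-N-methoxy-N-methylacetamide, via aryl formate 10 (not isolated)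
Conditions: mCPBA, CH2Cl2, 0 °C to rt; aq. Na2S2O3/NaHCO3 wash; then K2CO3 (cat.), MeOH, rt, Ar
Reagents that add atoms: 3-chloroperoxybenzoic acid, OOC(=O)c1cccc(Cl)c1 (one oxygen atom)
Why: Baeyer–Villiger (Dakin-type) oxidation in which the 2,4,6-trioxygenated aryl group migrates in preference to hydrogen; the formate is methanolysed only after the peracid is removed, so the oxidation-prone phenol never meets the oxidant.

Step 6
Reactants: 11 2-[4-(2-hydroxy-3,5-dimethoxyphenoxy)-3,5-dimethoxyphenoxy]-N-methoxy-N-methylacetamide; 3 5-(4-bromo-2,6-dimethoxyphenoxy)-1,2,3-trimethoxybenzene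
Product: 12 2-(ArO)-N-methoxy-N-methylacetamide
Conditions: CuI (20 mol%), picolinic acid (40 mol%), K3PO4, DMSO, 100 °C, Ar; 3 (1.3 equiv)
Reagents that add atoms: none
Why: Ullmann diaryl ether coupling under the CuI/picolinic acid conditions made for ortho-disubstituted phenols, with an unhindered aryl bromide as partner and only methyl ethers and a tertiary N-methoxy amide as spectators.

Step 7
Reactants: 12 2-(ArO)-N-methoxy-N-methylacetamide; 13 methyl (2E)-3-methoxybut-2-enoate
Product: 15 methyl (2E)-6-(ArO)-3-methoxy-5-oxohex-2-enoate, via lithium dienolate 14 (not isolated)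
Conditions: 13 (1.6 equiv), LDA (1.6 equiv), THF, −78 °C; then 12, −78 to −40 °C; AcOH quench at −78 °C
Reagents that add atoms: none
Why: Vinylogous Claisen acylation, in which the lithium dienolate of a 3-alkoxycrotonate is acylated at its γ-carbon and the chelated tetrahedral adduct of the Weinreb amide lasts until the quench, so the acidic product neither protonates the dienolate nor is attacked twice; the E geometry of 13 is kept.

Step 8
Reactants: 15 methyl (2E)-6-(ArO)-3-methoxy-5-oxohex-2-enoate
Product: 17 2-(ArO)-5-methoxybenzene-1,3-diol, via cyclohexenedione 16 (not isolated)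
Conditions: NaOMe (5 equiv), degassed MeOH, sealed tube, 100 °C, Ar; then 1 M HCl, 0 °C
Reagents that add atoms: none
Why: Proposed new method: methoxide reversibly deprotonates 15 at C4 and C6; the C6 enolate, stabilised by the ketone and the aryloxy group, attacks the ester carbonyl C1, methoxide leaves, and the cyclohexenedione 16 enolises irreversibly to the arene. The closest known reaction types are the Claisen cyclisation of 3,5,7-triketo esters to acylphloroglucinols and the methoxide-induced conversion of 4-methoxy-6-methyl-2-pyrone into 5-methoxyresorcinol through the analogous ring-opened enol-ether ester. Ring A closes in a 6-(enolendo)-exo-trig mode, and the one transient stereocentre of 16 is lost on aromatisation, so no stereo control is needed. The step needs C- over O-acylation. The C3 enol ether prevents deprotonation at C2, so the ester stays electrophilic, and the E double bond holds C1 and C4 cis. O-acylation gives only a neutral 4-methoxy-2-pyrone that methoxide reopens, which leaves the aromatising C–C closure as the only irreversible exit.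

Step 9
Reactants: 17 2-(ArO)-5-methoxybenzene-1,3-diol
Product: 18 2-[4-[2-[3,5-dihydroxy-4-(3,4,5-trihydroxyphenoxy)phenoxy]-3,5-dihydroxyphenoxy]-3,5-dihydroxyphenoxy]benzene-1,3,5-triol
Conditions: BBr3 (25 equiv), CH2Cl2, −78 °C to rt, Ar; MeOH then H2O at 0 °C; work-up under Ar
Reagents that add atoms: none
Why: BBr3 ether cleavage (Lewis acid complexation, then bromide SN2 at methyl) should remove all ten methyl groups, while the aryl–O–aryl bonds offer no sp3 carbon and survive.

**Compound list**

1 | 4-bromo-2,6-dimethoxyphenol | COc1cc(Br)cc(OC)c1O | starting material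
2 | (3,4,5-trimethoxyphenyl)boronic acid | COc1cc(B(O)O)cc(OC)c1OC | starting material
3 | 5-(4-bromo-2,6-dimethoxyphenoxy)-1,2,3-trimethoxybenzene | COc1cc(Br)cc(OC)c1Oc1cc(OC)c(OC)c(OC)c1 | intermediate
4 | 2-bromo-4,6-dimethoxybenzaldehyde | COc1cc(Br)c(C=O)c(OC)c1 | starting material
5 | 2-(4-bromo-2,6-dimethoxyphenoxy)-4,6-dimethoxybenzaldehyde | COc1cc(Oc2c(OC)cc(Br)cc2OC)c(C=O)c(OC)c1 | intermediate
6 | 2-[2,6-dimethoxy-4-(4,4,5,5-tetramethyl-1,3,2-dioxaborolan-2-yl)phenoxy]-4,6-dimethoxybenzaldehyde | COc1cc(Oc2c(OC)cc(B3OC(C)(C)C(C)(C)O3)cc2OC)c(C=O)c(OC)c1 | intermediate (not isolated)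
7 | 2-(4-hydroxy-2,6-dimethoxyphenoxy)-4,6-dimethoxybenzaldehyde | COc1cc(Oc2c(OC)cc(O)cc2OC)c(C=O)c(OC)c1 | intermediate
8 | 2-chloro-N-methoxy-N-methylacetamide | CON(C)C(=O)CCl | starting material
9 | 2-[4-(2-formyl-3,5-dimethoxyphenoxy)-3,5-dimethoxyphenoxy]-N-methoxy-N-methylacetamide | COc1cc(Oc2c(OC)cc(OCC(=O)N(C)OC)cc2OC)c(C=O)c(OC)c1 | intermediate
10 | 2-[2,6-dimethoxy-4-[2-[methoxy(methyl)amino]-2-oxoethoxy]phenoxy]-4,6-dimethoxyphenyl formate | COc1cc(Oc2c(OC)cc(OCC(=O)N(C)OC)cc2OC)c(OC=O)c(OC)c1 | intermediate (not isolated)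
11 | 2-[4-(2-hydroxy-3,5-dimethoxyphenoxy)-3,5-dimethoxyphenoxy]-N-methoxy-N-methylacetamide | COc1cc(Oc2c(OC)cc(OCC(=O)N(C)OC)cc2OC)c(O)c(OC)c1 | intermediate
12 | 2-(ArO)-N-methoxy-N-methylacetamide (rings B–E with the Weinreb amide chain) | CON(C)C(=O)COc1cc(OC)c(Oc2cc(OC)cc(OC)c2Oc2cc(OC)c(Oc3cc(OC)c(OC)c(OC)c3)c(OC)c2)c(OC)c1 | intermediate
13 | methyl (2E)-3-methoxybut-2-enoate | CO/C(C)=C/C(=O)OC | starting material
14 | lithium 1,3-dimethoxybuta-1,3-dien-1-olate (enolate geometry not defined) | [Li+].C=C(OC)C=C([O-])OC | intermediate (not isolated)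
15 | methyl (2E)-6-(ArO)-3-methoxy-5-oxohex-2-enoate | COC(=O)/C=C(/OC)CC(=O)COc1cc(OC)c(Oc2cc(OC)cc(OC)c2Oc2cc(OC)c(Oc3cc(OC)c(OC)c(OC)c3)c(OC)c2)c(OC)c1 | intermediate
16 | 2-(ArO)-5-methoxycyclohex-4-ene-1,3-dione (racemic at C2, transient) | COC1=CC(=O)C(Oc2cc(OC)c(Oc3cc(OC)cc(OC)c3Oc3cc(OC)c(Oc4cc(OC)c(OC)c(OC)c4)c(OC)c3)c(OC)c2)C(=O)C1 | intermediate (not isolated)
17 | 2-(ArO)-5-methoxybenzene-1,3-diol | COc1cc(O)c(Oc2cc(OC)c(Oc3cc(OC)cc(OC)c3Oc3cc(OC)c(Oc4cc(OC)c(OC)c(OC)c4)c(OC)c3)c(OC)c2)c(O)c1 | intermediate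
18 | 2-[4-[2-[3,5-dihydroxy-4-(3,4,5-trihydroxyphenoxy)phenoxy]-3,5-dihydroxyphenoxy]-3,5-dihydroxyphenoxy]benzene-1,3,5-triol (achiral) | Oc1cc(O)c(Oc2cc(O)c(Oc3cc(O)cc(O)c3Oc3cc(O)c(Oc4cc(O)c(O)c(O)c4)c(O)c3)c(O)c2)c(O)c1 | target

**Totals**
Total steps: 9. Longest linear sequence: 8 (steps 2–9 from 1 and 4); step 1 supplies 3 for step 6.

**Steps most likely to fail**

Step 8 (proposed new method). The carbon Claisen closure may lose to retro-Claisen cleavage of the C4–C5 bond by methoxide, or the material may stay in the reversible lactone manifold without closing through carbon. The fallback uses known chemistry and buys ring A as 2,4,6-trimethoxyphenol. It sets out from 5. Ullmann coupling of 5 with 2,4,6-trimethoxyphenol (CuI, picolinic acid, K3PO4, DMSO, 100 °C) should give 2-[2,6-dimethoxy-4-(2,4,6-trimethoxyphenoxy)phenoxy]-4,6-dimethoxybenzaldehyde F1. Baeyer–Villiger oxidation with mCPBA gives the aryl formate F2, and methanolysis gives the phenol F3. Ullmann coupling of F3 with 3, as in step 6, gives the dodecamethyl ether of the target F4. BBr3 as in step 9 then returns to the route at 18.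

Step 7. The dienolate may be acylated at its α-carbon instead of its γ-carbon, or may be quenched by proton transfer from the OCH2 group of the amide. The fallback builds the chain from the free diketo ester and reaches the enol ether through the lactone. It sets out from 12. The dianion of methyl acetoacetate F5 (NaH, then n-BuLi, THF, 0 °C) is acylated at its terminal carbon by 12 to give methyl 6-(ArO)-3,5-dioxohexanoate F6. DBU in toluene at 80 °C lactonises it to the 4-hydroxy-2-pyrone F7, and Me2SO4/K2CO3 in acetone gives the 4-methoxy-2-pyrone F8. Under the conditions of step 8, methoxide opens the lactone of F8 to the E ester 15 in the flask, where the route is rejoined.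

Step 6. C–O bond formation at the doubly ortho-substituted phenoxide may be slow, with hydrodebromination of the aryl bromide and base-induced erosion of the amide at 100 °C. The fallback reverses the polarity of the aryl partner and works at room temperature. It sets out from 3. Pd-catalysed borylation with tetrahydroxydiboron (XPhos Pd G2, KOAc, EtOH, 80 °C) gives [3,5-dimethoxy-4-(3,4,5-trimethoxyphenoxy)phenyl]boronic acid F9. Chan–Lam coupling of F9 with 11 (Cu(OAc)2, pyridine, 4 Å MS, CH2Cl2, dry air, rt), as in step 1, forms the same ether and rejoins the route at 12.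

**Further compounds**

F1 | step 8 | 2-[2,6-dimethoxy-4-(2,4,6-trimethoxyphenoxy)phenoxy]-4,6-dimethoxybenzaldehyde | COc1cc(Oc2c(OC)cc(Oc3c(OC)cc(OC)cc3OC)cc2OC)c(C=O)c(OC)c1
F2 | step 8 | 2-[2,6-dimethoxy-4-(2,4,6-trimethoxyphenoxy)phenoxy]-4,6-dimethoxyphenyl formate | COc1cc(Oc2c(OC)cc(Oc3c(OC)cc(OC)cc3OC)cc2OC)c(OC=O)c(OC)c1
F3 | step 8 | 2-[2,6-dimethoxy-4-(2,4,6-trimethoxyphenoxy)phenoxy]-4,6-dimethoxyphenol | COc1cc(Oc2c(OC)cc(Oc3c(OC)cc(OC)cc3OC)cc2OC)c(O)c(OC)c1
F4 | step 8 | 2-(ArO)-1,3,5-trimethoxybenzene (dodecamethyl ether of the target) | COc1cc(OC)c(Oc2cc(OC)c(Oc3cc(OC)cc(OC)c3Oc3cc(OC)c(Oc4cc(OC)c(OC)c(OC)c4)c(OC)c3)c(OC)c2)c(OC)c1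
F5 | step 7 | sodium lithium dianion of methyl acetoacetate | [Na+].[Li+].C=C([O-])C=C([O-])OC
F6 | step 7 | methyl 6-(ArO)-3,5-dioxohexanoate | COC(=O)CC(=O)CC(=O)COc1cc(OC)c(Oc2cc(OC)cc(OC)c2Oc2cc(OC)c(Oc3cc(OC)c(OC)c(OC)c3)c(OC)c2)c(OC)c1
F7 | step 7 | 6-[(ArO)methyl]-4-hydroxy-2H-pyran-2-one | O=c1cc(O)cc(COc2cc(OC)c(Oc3cc(OC)cc(OC)c3Oc3cc(OC)c(Oc4cc(OC)c(OC)c(OC)c4)c(OC)c3)c(OC)c2)o1
F8 | step 7 | 6-[(ArO)methyl]-4-methoxy-2H-pyran-2-one | COc1cc(COc2cc(OC)c(Oc3cc(OC)cc(OC)c3Oc3cc(OC)c(Oc4cc(OC)c(OC)c(OC)c4)c(OC)c3)c(OC)c2)oc(=O)c1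
F9 | step 6 | [3,5-dimethoxy-4-(3,4,5-trimethoxyphenoxy)phenyl]boronic acid | COc1cc(B(O)O)cc(OC)c1Oc1cc(OC)c(OC)c(OC)c1
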